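**Assumption:** the antipode of the chiral ligand in step 1 is the one that gives the (R)-boronate 2 (to be confirmed by Mosher analysis of 3); DMDO is used as a titrated acetone solution.

## Retrosynthetic overview

1. Target ⇒ diol 26 (acylation at C8–OH, desilylation at C5–O) ⇒ 2-acyl-2-hydroxycycloheptanone 25 (hydroxyl-directed ketone reduction).
2. Key step: 25 ⇒ cyclohexanol 23 by a one-carbon ring expansion (oxidative α-ketol 1,2-shift, C7 set by transfer from the carbinol); 23 ⇒ keto-lactone 17 + diazo enone 21.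
3. 17 ⇒ enone 9 by conjugate addition of a masked-acrylate cuprate, α-bromination and carboxylate SN2 lactonisation (cis-fused γ-lactone).
4. 9 ⇒ cyclohex-2-enone by asymmetric β-borylation/oxidation, silylation, dehydrogenation and anti α'-methylation.
5. Ring order: six-membered carbocycle (from 1) → γ-lactone → seven-membered ring by ring expansion.

## Route

Step 1
Reactants: 1 cyclohex-2-en-1-one
Product: 3 (R)-3-hydroxycyclohexan-1-one, via boryl ketone 2 (not isolated)
Conditions: CuCl (3 mol %), Josiphos-type ligand (3 mol %), NaOt-Bu (5 mol %), B2pin2 (1.1 equiv), MeOH (2 equiv), THF, rt; then NaBO3·4H2O, THF/H2O, rt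
Reagents that add atoms: sodium perborate [Na+].[O-]OB=O; bis(pinacolato)diboron CC1(C)OB(OC1(C)C)B1OC(C)(C)C(C)(C)O1 (boron of 2 only)
Why: Cu(I)–boryl conjugate addition (Yun-type asymmetric β-borylation) sets C3 under ligand control, and perborate oxidation of the C–B bond proceeds with retention.

Step 2
Reactants: 3 (R)-3-hydroxycyclohexan-1-one
Product: 4 (R)-3-[(tert-butyldimethylsilyl)oxy]cyclohexan-1-one
Conditions: TBSCl, imidazole, DMF, 0 °C → rt
Reagents that add atoms: tert-butyldimethylsilyl chloride CC(C)(C)[Si](C)(C)Cl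
Why: Standard silyl ether formation under mild base, which avoids β-elimination of the aldol-type hydroxy ketone and leaves the stereocentre untouched.

Step 3
Reactants: 4 (R)-3-[(tert-butyldimethylsilyl)oxy]cyclohexan-1-one
Product: 6 (R)-5-[(tert-butyldimethylsilyl)oxy]cyclohex-2-en-1-one, via lithium enolate 5 (not isolated)
Conditions: LDA, THF, −78 °C; then N-tert-butylbenzenesulfinimidoyl chloride, −78 °C
Reagents that add atoms: none
Why: Kinetic deprotonation occurs at the CH2 remote from the silyloxy group and the Mukaiyama dehydrogenation (S-alkylation, syn-elimination) gives the enone without touching C5.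

Step 4
Reactants: 6 (R)-5-[(tert-butyldimethylsilyl)oxy]cyclohex-2-en-1-one; 7 iodomethane
Product: 9 (5R,6S)-5-[(tert-butyldimethylsilyl)oxy]-6-methylcyclohex-2-en-1-one, via lithium dienolate 8 (not isolated)
Conditions: LDA (1.05 equiv), THF, −78 °C; MeI, DMPU, −78 → −45 °C; AcOH quench at −78 °C
Reagents that add atoms: none
Why: Kinetic α'-enolate alkylation, in which MeI approaches anti to the adjacent silyloxy group and so sets the 5,6-trans methyl centre (6S); the cold quench prevents loss of silyloxide and epimerisation.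

Step 5
Reactants: 9 (5R,6S)-5-[(tert-butyldimethylsilyl)oxy]-6-methylcyclohex-2-en-1-one; 10 2-bromo-3,3-dimethoxyprop-1-ene
Product: 13 (3R,5R,6S)-5-[(tert-butyldimethylsilyl)oxy]-3-(3,3-dimethoxyprop-1-en-2-yl)-6-methyl-1-[(trimethylsilyl)oxy]cyclohex-1-ene, via vinyllithium 11 (not isolated), via cuprate 12 (not isolated)
Conditions: 10 (2.2 equiv), t-BuLi (4.4 equiv), Et2O, −78 °C; CuBr·SMe2 (1.1 equiv), −78 → −40 °C; then 9, TMSCl, THF, −78 °C; Et3N then NH4Cl/NH3 work-up
Reagents that add atoms: chlorotrimethylsilane C[Si](C)(C)Cl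
Why: TMSCl-accelerated conjugate addition of the Marino–Farina masked-acrylate cuprate occurs axially and anti to the C5 silyloxy group (3,5-trans), and the enolate is trapped regiospecifically as the silyl enol ether.

Step 6
Reactants: 13 (3R,5R,6S)-5-[(tert-butyldimethylsilyl)oxy]-3-(3,3-dimethoxyprop-1-en-2-yl)-6-methyl-1-[(trimethylsilyl)oxy]cyclohex-1-ene
Product: 15 2-[(1S,2S,4S,5R)-2-bromo-5-[(tert-butyldimethylsilyl)oxy]-4-methyl-3-oxocyclohexyl]prop-2-enal, via bromo ketone acetal 14 (not isolated)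
Conditions: NBS, THF, −78 → 0 °C; then PPTS, acetone/H2O, rt
Reagents that add atoms: N-bromosuccinimide O=C1CCC(=O)N1Br; water O
Why: Electrophilic bromination of the silyl enol ether is regiospecific and occurs anti to the adjacent axial side chain, and the allylic acetal hydrolyses under conditions that spare the TBS ether.

Step 7
Reactants: 15 2-[(1S,2S,4S,5R)-2-bromo-5-[(tert-butyldimethylsilyl)oxy]-4-methyl-3-oxocyclohexyl]prop-2-enal
Product: 17 (3aS,5R,6S,7aR)-5-[(tert-butyldimethylsilyl)oxy]-6-methyl-3-methylidenehexahydro-1-benzofuran-2,7-dione, via bromo acid 16 (not isolated)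
Conditions: NaClO2, NaH2PO4, 2-methylbut-2-ene, t-BuOH/H2O, 0 °C; then NaHCO3 (aq), rt
Reagents that add atoms: sodium chlorite [Na+].[O-]Cl=O
Why: Pinnick oxidation gives the acrylic acid, whose carboxylate displaces the activated α-keto bromide (5-exo-tet SN2, inversion) to close the cis-fused α-methylene-γ-lactone (7aR).

Step 8
Reactants: 18 (E)-pent-3-en-2-one
Product: 21 (E)-1-diazopent-3-en-2-one, via lithium dienolate 19 (not isolated), via trifluoroacetyl diketone 20 (not isolated)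
Conditions: LiHMDS, THF, −78 °C; CF3CO2CH2CF3; aq. HCl work-up, crude used; then MsN3, Et3N, H2O, MeCN, rt
Reagents that add atoms: methanesulfonyl azide CS(=O)(=O)N=[N+]=[N-]; 2,2,2-trifluoroethyl trifluoroacetate O=C(OCC(F)(F)F)C(F)(F)F (trifluoroacetyl group of 20 only)
Why: Danheiser detrifluoroacetylative diazo transfer, the standard route to α'-diazo enones, with kinetic enolisation at the methyl group and retention of the E-alkene.

Step 9
Reactants: 17 (3aS,5R,6S,7aR)-5-[(tert-butyldimethylsilyl)oxy]-6-methyl-3-methylidenehexahydro-1-benzofuran-2,7-dione; 21 (E)-1-diazopent-3-en-2-one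
Product: 23 (3aS,5R,6S,7R,7aR)-5-[(tert-butyldimethylsilyl)oxy]-7-[(E)-1-diazo-2-oxopent-3-en-1-yl]-7-hydroxy-6-methyl-3-methylidenehexahydro-1-benzofuran-2(3H)-one, via lithiated diazoketone 22 (not isolated)
Conditions: 21 (1.2 equiv), LDA, THF, −78 °C; then 17, −78 °C; AcOH quench at −78 °C
Reagents that add atoms: none
Why: Aldol-type addition of a lithiated α-diazoketone (Schöllkopf/Wenkert) to the activated α-acyloxy ketone, with equatorial attack because the axial lactone carbon at C3a blocks the axial trajectory, giving the 7R carbinol (OH axial, anti to the OTBS face).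

Step 10
Reactants: 23 (3aS,5R,6S,7R,7aR)-5-[(tert-butyldimethylsilyl)oxy]-7-[(E)-1-diazo-2-oxopent-3-en-1-yl]-7-hydroxy-6-methyl-3-methylidenehexahydro-1-benzofuran-2(3H)-one
Product: 25 (3aS,5R,6S,7R,8aR)-7-[(E)-but-2-enoyl]-5-[(tert-butyldimethylsilyl)oxy]-7-hydroxy-6-methyl-3-methylidenehexahydro-2H-cyclohepta[b]furan-2,8(3H)-dione, via vicinal diketone 24 (not isolated)
Conditions: DMDO (1.2 equiv, acetone), CH2Cl2, 4 Å MS, −78 → −40 °C; volatiles removed cold; then Zn(OTf)2 (20 mol %), CH2Cl2, −20 → 0 °C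
Reagents that add atoms: dimethyldioxirane CC1(C)OO1
Why: Proposed new method: DMDO turns the diazo carbon into a ketone (known for α-diazoketones) and unmasks a tertiary α-hydroxy 1,2-diketone whose central carbonyl is highly electrophilic; Zn(II) chelation of the carbinol oxygen and that carbonyl (syn-periplanar O–C–C=O) triggers a suprafacial 1,2-shift of the electron-richer ring carbon C6 (CHMe) in preference to the acyloxy-bearing C7a, which enlarges the cyclohexane to the cycloheptanone, relieves the vicinal-dicarbonyl repulsion and transfers the carbinol configuration of 23 to the new quaternary C7 (hydroxyl on the lactone face, crotonoyl on the OTBS face); the closest known reactions are the Lewis-acid α-ketol (acyloin) rearrangement of 1-acylcycloalkanols (steroid D-homoannulation) and of β-hydroxy α-keto esters, not yet shown as a one-pot diazo oxidation/6→7 enlargement onto an enone-substituted 1,2-dione.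

Step 11
Reactants: 25 (3aS,5R,6S,7R,8aR)-7-[(E)-but-2-enoyl]-5-[(tert-butyldimethylsilyl)oxy]-7-hydroxy-6-methyl-3-methylidenehexahydro-2H-cyclohepta[b]furan-2,8(3H)-dione
Product: 26 (3aS,5R,6S,7S,8S,8aR)-7-[(E)-but-2-enoyl]-5-[(tert-butyldimethylsilyl)oxy]-7,8-dihydroxy-6-methyl-3-methylideneoctahydro-2H-cyclohepta[b]furan-2-one
Conditions: Me4NBH(OAc)3, MeCN/AcOH (1:1), −30 °C
Reagents that add atoms: none
Why: Hydroxyl-directed triacetoxyborohydride reduction (Evans–Saksena type) delivers hydride intramolecularly from the C7 hydroxyl face to the more electrophilic saturated α-acyloxy ketone, giving the trans-7,8-diol (8S) without conjugate reduction of the enone or the methylene lactone.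

Step 12
Reactants: 26 (3aS,5R,6S,7S,8S,8aR)-7-[(E)-but-2-enoyl]-5-[(tert-butyldimethylsilyl)oxy]-7,8-dihydroxy-6-methyl-3-methylideneoctahydro-2H-cyclohepta[b]furan-2-one; 27 3-methylbutanoyl chloride
Product: 29 (3aS,5R,6S,7S,8S,8aR)-7-[(E)-but-2-enoyl]-5,7-dihydroxy-6-methyl-3-methylidene-2-oxooctahydro-2H-cyclohepta[b]furan-8-yl 3-methylbutanoate, via silyl ether ester 28 (not isolated)
Conditions: 27, DMAP, pyridine, CH2Cl2, 0 °C → rt; MeOH (destroys excess 27); then HF·pyridine, THF, 0 °C → rt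
Reagents that add atoms: none
Why: DMAP-catalysed acylation esterifies the only free secondary hydroxyl (the tertiary α-ketol OH is inert, C5–O is silylated), and HF·pyridine then removes the TBS group without harming the enone, ester or methylene lactone.

## Compound list

1 | cyclohex-2-en-1-one | O=C1C=CCCC1 | starting material
2 | (R)-3-(4,4,5,5-tetramethyl-1,3,2-dioxaborolan-2-yl)cyclohexan-1-one | C1[C@@H](B2OC(C)(C)C(C)(C)O2)CC(=O)CC1 | intermediate
3 | (R)-3-hydroxycyclohexan-1-one | C1[C@@H](O)CC(=O)CC1 | intermediate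
4 | (R)-3-[(tert-butyldimethylsilyl)oxy]cyclohexan-1-one | C1[C@@H](O[Si](C)(C)C(C)(C)C)CC(=O)CC1 | intermediate
5 | lithium (R)-5-[(tert-butyldimethylsilyl)oxy]cyclohex-1-en-1-olate | C1[C@@H](O[Si](C)(C)C(C)(C)C)CC(O[Li])=CC1 | intermediate
6 | (R)-5-[(tert-butyldimethylsilyl)oxy]cyclohex-2-en-1-one | C1[C@@H](O[Si](C)(C)C(C)(C)C)CC(=O)C=C1 | intermediate
7 | iodomethane | CI | starting material
8 | lithium (R)-3-[(tert-butyldimethylsilyl)oxy]cyclohexa-1,5-dien-1-olate | C1[C@@H](O[Si](C)(C)C(C)(C)C)C=C(O[Li])C=C1 | intermediate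
9 | (5R,6S)-5-[(tert-butyldimethylsilyl)oxy]-6-methylcyclohex-2-en-1-one | C1[C@@H](O[Si](C)(C)C(C)(C)C)[C@H](C)C(=O)C=C1 | intermediate
10 | 2-bromo-3,3-dimethoxyprop-1-ene | C=C(Br)C(OC)OC | starting material
11 | (3,3-dimethoxyprop-1-en-2-yl)lithium | [Li]C(=C)C(OC)OC | intermediate
12 | lithium bis(3,3-dimethoxyprop-1-en-2-yl)cuprate | [Li+].C=C([Cu-]C(=C)C(OC)OC)C(OC)OC | intermediate
13 | (3R,5R,6S)-5-[(tert-butyldimethylsilyl)oxy]-3-(3,3-dimethoxyprop-1-en-2-yl)-6-methyl-1-[(trimethylsilyl)oxy]cyclohex-1-ene | C1[C@@H](O[Si](C)(C)C(C)(C)C)[C@H](C)C(O[Si](C)(C)C)=C[C@@H]1C(=C)C(OC)OC | intermediate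
14 | (2S,3S,5R,6S)-2-bromo-5-[(tert-butyldimethylsilyl)oxy]-3-(3,3-dimethoxyprop-1-en-2-yl)-6-methylcyclohexan-1-one | C1[C@@H](O[Si](C)(C)C(C)(C)C)[C@H](C)C(=O)[C@@H](Br)[C@@H]1C(=C)C(OC)OC | intermediate
15 | 2-[(1S,2S,4S,5R)-2-bromo-5-[(tert-butyldimethylsilyl)oxy]-4-methyl-3-oxocyclohexyl]prop-2-enal | C1[C@@H](O[Si](C)(C)C(C)(C)C)[C@H](C)C(=O)[C@@H](Br)[C@@H]1C(=C)C=O | intermediate
16 | 2-[(1S,2S,4S,5R)-2-bromo-5-[(tert-butyldimethylsilyl)oxy]-4-methyl-3-oxocyclohexyl]prop-2-enoic acid | C1[C@@H](O[Si](C)(C)C(C)(C)C)[C@H](C)C(=O)[C@@H](Br)[C@@H]1C(=C)C(=O)O | intermediate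
17 | (3aS,5R,6S,7aR)-5-[(tert-butyldimethylsilyl)oxy]-6-methyl-3-methylidenehexahydro-1-benzofuran-2,7-dione | C=C1C(=O)O[C@@H]2[C@H]1C[C@@H](O[Si](C)(C)C(C)(C)C)[C@H](C)C2=O | intermediate
18 | (E)-pent-3-en-2-one | C/C=C/C(C)=O | starting material
19 | lithium (E)-penta-1,3-dien-2-olate | C/C=C/C(=C)O[Li] | intermediate
20 | (E)-1,1,1-trifluorohept-5-ene-2,4-dione | C/C=C/C(=O)CC(=O)C(F)(F)F | intermediate
21 | (E)-1-diazopent-3-en-2-one | C/C=C/C(=O)C=[N+]=[N-] | intermediate
22 | [(E)-1-diazo-2-oxopent-3-en-1-yl]lithium | C/C=C/C(=O)C([Li])=[N+]=[N-] | intermediate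
23 | (3aS,5R,6S,7R,7aR)-5-[(tert-butyldimethylsilyl)oxy]-7-[(E)-1-diazo-2-oxopent-3-en-1-yl]-7-hydroxy-6-methyl-3-methylidenehexahydro-1-benzofuran-2(3H)-one | C=C1C(=O)O[C@@H]2[C@H]1C[C@@H](O[Si](C)(C)C(C)(C)C)[C@H](C)[C@@]2(O)C(=[N+]=[N-])C(=O)/C=C/C | intermediate
24 | (3aS,5R,6S,7S,7aR)-5-[(tert-butyldimethylsilyl)oxy]-7-hydroxy-6-methyl-3-methylidene-7-[(E)-2-oxopent-3-enoyl]hexahydro-1-benzofuran-2(3H)-one | C=C1C(=O)O[C@@H]2[C@H]1C[C@@H](O[Si](C)(C)C(C)(C)C)[C@H](C)[C@@]2(O)C(=O)C(=O)/C=C/C | intermediate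
25 | (3aS,5R,6S,7R,8aR)-7-[(E)-but-2-enoyl]-5-[(tert-butyldimethylsilyl)oxy]-7-hydroxy-6-methyl-3-methylidenehexahydro-2H-cyclohepta[b]furan-2,8(3H)-dione | C=C1C(=O)O[C@@H]2[C@H]1C[C@@H](O[Si](C)(C)C(C)(C)C)[C@H](C)[C@@](O)(C(=O)/C=C/C)C2=O | intermediate
26 | (3aS,5R,6S,7S,8S,8aR)-7-[(E)-but-2-enoyl]-5-[(tert-butyldimethylsilyl)oxy]-7,8-dihydroxy-6-methyl-3-methylideneoctahydro-2H-cyclohepta[b]furan-2-one | C=C1C(=O)O[C@@H]2[C@H]1C[C@@H](O[Si](C)(C)C(C)(C)C)[C@H](C)[C@@](O)(C(=O)/C=C/C)[C@H]2O | intermediate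
27 | 3-methylbutanoyl chloride | CC(C)CC(=O)Cl | starting material
28 | (3aS,5R,6S,7S,8S,8aR)-7-[(E)-but-2-enoyl]-5-[(tert-butyldimethylsilyl)oxy]-7-hydroxy-6-methyl-3-methylidene-2-oxooctahydro-2H-cyclohepta[b]furan-8-yl 3-methylbutanoate | C=C1C(=O)O[C@@H]2[C@H]1C[C@@H](O[Si](C)(C)C(C)(C)C)[C@H](C)[C@@](O)(C(=O)/C=C/C)[C@H]2OC(=O)CC(C)C | intermediate
29 | (3aS,5R,6S,7S,8S,8aR)-7-[(E)-but-2-enoyl]-5,7-dihydroxy-6-methyl-3-methylidene-2-oxooctahydro-2H-cyclohepta[b]furan-8-yl 3-methylbutanoate | C=C1C(=O)O[C@@H]2[C@H]1C[C@@H](O)[C@H](C)[C@@](O)(C(=O)/C=C/C)[C@H]2OC(=O)CC(C)C | target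

## Step count and risk

Total step count: 12. Longest linear sequence: 11 (steps 1–7 and 9–12; step 8 is the side branch that makes 21).

The three steps most likely to fail:

**Step 10 (the proposed oxidative α-ketol ring expansion).** The risks are competing oxa-Michael closure of the hydroxy ene-dione, migration of C7a instead of C6, and rearrangement through the non-chelated rotamer, which would give the C7 epimer.

**Step 11 (chemoselective directed reduction).** The enone carbonyl is also α to the directing hydroxyl and may be reduced competitively. The fallback sets out from 25. Excess Me4NBH(OAc)3 (6 equiv, MeCN/AcOH, rt) reduces both ketones under direction of the C7 hydroxyl to (3aS,5R,6S,7R,8S,8aR)-5-[(tert-butyldimethylsilyl)oxy]-7,8-dihydroxy-7-[(E)-1-hydroxybut-2-en-1-yl]-6-methyl-3-methylideneoctahydro-2H-cyclohepta[b]furan-2-one F1 (side-chain carbinol configuration irrelevant). MnO2 (CH2Cl2, rt) then re-oxidises only the allylic carbinol to the enone. It comes back to the route at 26.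

**Step 4 (α'-methylation of a β-silyloxy dienolate).** The risks are E1cB loss of silyloxide with aromatisation to phenol, and erosion of the trans ratio. The fallback sets out from 6. HF·pyridine (THF, 0 °C) removes the silyl group to give (R)-5-hydroxycyclohex-2-en-1-one F2. LDA (2.2 equiv, THF, −78 °C) forms the alkoxide–dienolate dianion, whose alkoxide cannot leave, and MeI alkylates it anti to the alkoxide (Fráter–Seebach-type) to give (5R,6S)-5-hydroxy-6-methylcyclohex-2-en-1-one F3. TBSCl/imidazole re-silylates it. It comes back to the route at 9.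

## Further compounds

F1 | step 11 | (3aS,5R,6S,7R,8S,8aR)-5-[(tert-butyldimethylsilyl)oxy]-7,8-dihydroxy-7-[(E)-1-hydroxybut-2-en-1-yl]-6-methyl-3-methylideneoctahydro-2H-cyclohepta[b]furan-2-one | C=C1C(=O)O[C@@H]2[C@H]1C[C@@H](O[Si](C)(C)C(C)(C)C)[C@H](C)[C@@](O)(C(O)/C=C/C)[C@H]2O
F2 | step 4 | (R)-5-hydroxycyclohex-2-en-1-one | C1[C@@H](O)CC(=O)C=C1
F3 | step 4 | (5R,6S)-5-hydroxy-6-methylcyclohex-2-en-1-one | C1[C@@H](O)[C@H](C)C(=O)C=C1
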